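The plan removes ring A (C4a, C5, C6, C7, C8, C8a) from the naphthazarin. Because this ring is a symmetrical benzene carrying oxygen only at C5 and C8, it can be annulated onto a 1,4-benzoquinone that already bears the complete C2 side chain with its (S)-carbinol carbon. In a single operation, cycloaddition of 1,4-bis(trimethylsilyloxy)cyclohexa-1,3-diene forms C4a–C5 and C8–C8a, and enolisation followed by Alder–Rickert loss of ethylene leaves the aromatic ring with both oxygens installed. The precursor is the (S)-configured 2-(1-silyloxy-4-methylpent-3-enyl)-1,4-benzoquinone, reached by Weinreb acylation, oxazaborolidine reduction, silylation and oxidative demethylation.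

Key step: step 7

Assumption: the two naphthazarin tautomers of alkannin interconvert freely, so the compounds are drawn with the side chain on the quinone ring as in the target, and any peri O-to-O silyl shift before step 9 converges on the same product.

Step 1
Reactants: 1 4-methylpent-3-enoic acid
Product: 3 N-methoxy-N,4-dimethylpent-3-enamide, via 1-(4-methylpent-3-enoyl)imidazole 2 (not isolated)
Conditions: 1,1'-carbonyldiimidazole (CDI, 1.1 equiv), CH2Cl2, 0 °C to 25 °C; then MeNH(OMe)·HCl (1.2 equiv), 25 °C
Reagents that add atoms: N,O-dimethylhydroxylamine hydrochloride, CNOC.Cl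
Why: Activation of the acid as its acyl imidazolide followed by aminolysis is a standard Weinreb amide synthesis, and the near-neutral medium should leave the β,γ-alkene out of conjugation.

Step 2
Reactants: 4 1-bromo-2,5-dimethoxybenzene; 3 N-methoxy-N,4-dimethylpent-3-enamide
Product: 7 1-(2,5-dimethoxyphenyl)-4-methylpent-3-en-1-one, via (2,5-dimethoxyphenyl)lithium 5 (not isolated), via lithium hemiaminal adduct 6 (not isolated)
Conditions: n-BuLi (1.05 equiv), THF, −78 °C; then 3, −78 °C; sat. aq. NH4Cl, −78 °C to 0 °C
Reagents that add atoms: none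
Why: Bromine–lithium exchange gives the aryllithium, which adds once to the amide (Weinreb ketone synthesis) because the five-membered lithium chelate 6 persists until the cold, weakly acidic quench, which should also keep the β,γ-enone from moving into conjugation.

Step 3
Reactants: 7 1-(2,5-dimethoxyphenyl)-4-methylpent-3-en-1-one
Product: 9 (1S)-1-(2,5-dimethoxyphenyl)-4-methylpent-3-en-1-ol, via catechol borate ester 8 (not isolated)
Conditions: (R)-1-methyl-3,3-diphenyltetrahydro-1H,3H-pyrrolo[1,2-c][1,3,2]oxazaborole ((R)-Me-CBS, 0.1 equiv), catecholborane (1.5 equiv), toluene, −78 °C; then 1 M aq. NaOH work-up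
Reagents that add atoms: none
Why: Corey–Bakshi–Shibata reduction, in which the ketone binds the ring boron of the (R)-catalyst with its aryl group (the large substituent) turned away from the catalyst, so that hydride from the nitrogen-bound catecholborane reaches the Re face and sets the (S)-carbinol centre, while catecholborane should leave the trisubstituted alkene untouched at −78 °C.

Step 4
Reactants: 9 (1S)-1-(2,5-dimethoxyphenyl)-4-methylpent-3-en-1-ol
Product: 10 tert-butyl{[(1S)-1-(2,5-dimethoxyphenyl)-4-methylpent-3-en-1-yl]oxy}dimethylsilane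
Conditions: TBSCl (1.3 equiv), imidazole (2.5 equiv), DMF, 25 °C
Reagents that add atoms: tert-butyldimethylsilyl chloride, CC(C)(C)[Si](C)(C)Cl
Why: Imidazole-promoted silylation of a secondary alcohol forms only an O–Si bond, so the (S)-configuration is untouched, and the TBS ether is chosen to outlast the acidic oxidant of step 5 and the heat of step 7.

Step 5
Reactants: 10 tert-butyl{[(1S)-1-(2,5-dimethoxyphenyl)-4-methylpent-3-en-1-yl]oxy}dimethylsilane
Product: 11 2-[(1S)-1-(tert-butyldimethylsilyloxy)-4-methylpent-3-enyl]-1,4-benzoquinone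
Conditions: (NH4)2Ce(NO3)6 (2.5 equiv), MeCN/H2O (2:1), 0 °C, 10 in MeCN added to the oxidant
Reagents that add atoms: water, O
Why: Oxidative demethylation of a 1,4-dimethoxybenzene by tetravalent cerium proceeds through the arene radical cation, water adding at the two methoxy-bearing ring carbons and methanol leaving, and adding the substrate to excess oxidant in the cold should suppress biaryl coupling and spare the TBS ether and the alkene.

Step 6
Reactants: 12 cyclohexane-1,4-dione
Product: 14 1,4-bis(trimethylsilyloxy)cyclohexa-1,3-diene, via 4-(trimethylsilyloxy)cyclohex-3-en-1-one 13 (not isolated)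
Conditions: TMSOTf (2.2 equiv), Et3N (3 equiv), Et2O, 0 °C to 25 °C; pentane extraction, distillation
Reagents that add atoms: trimethylsilyl trifluoromethanesulfonate, C[Si](C)(C)OS(=O)(=O)C(F)(F)F
Why: Soft enolisation (silyl enol ether formation) silylates both carbonyls, and the second deprotonation should take the hydrogen that is both α to the remaining ketone and allylic to the first enol ether, which gives the conjugated 1,3-diene.

Step 7
Reactants: 11 2-[(1S)-1-(tert-butyldimethylsilyloxy)-4-methylpent-3-enyl]-1,4-benzoquinone; 14 1,4-bis(trimethylsilyloxy)cyclohexa-1,3-diene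
Product: 17 2-[(1S)-1-(tert-butyldimethylsilyloxy)-4-methylpent-3-enyl]-5,8-bis(trimethylsilyloxy)naphthalene-1,4-diol, via bicyclo[2.2.2]octenedione adduct 15 (not isolated), via bridged hydroquinone 16 (not isolated)
Conditions: 14 (1.5 equiv), o-xylene, 25 °C, Ar; then Et3N (0.1 equiv), 140 °C
Reagents that add atoms: none
Why: A normal-demand suprafacial [4+2] cycloaddition joins the two silyloxy-bearing termini of electron-rich diene 14 to the unsubstituted C5=C6 bond of quinone 11 (the future C4a and C8a) and gives enedione 15; catalytic Et3N, added only once the quinone is consumed, moves the two α-hydrogens to oxygen to give hydroquinone 16, and at 140 °C a retro-[4+2] ejects the CH2–CH2 bridge as ethylene. The closest known reaction type is the addition of oxygenated cyclohexa-1,3-dienes to quinones or alkynes followed by thermal ethylene extrusion (Diels–Alder then Alder–Rickert reaction), the classical entry to juglone-type and naphthazarin-type rings. Ring A is closed by an intermolecular [4+2] annulation that forms C4a–C5 and C8–C8a in one event, and it is unveiled as a benzene ring by the cycloreversion, which aromatisation drives. No stereocentre is created that survives, since the four sp3 centres of 15 are all erased. The (S)-carbinol carbon lies one bond outside the reacting π system and keeps its C–O bond as a silyl ether, a poor leaving group that should resist quinone-methide formation at the hydroquinone stage. The selectivity needed is between the two quinone C=C bonds, and the C2 side chain secures it by making C2=C3 more hindered and less electrophilic, while the symmetrical diene leaves no regiochemical choice.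

Step 8
Reactants: 17 2-[(1S)-1-(tert-butyldimethylsilyloxy)-4-methylpent-3-enyl]-5,8-bis(trimethylsilyloxy)naphthalene-1,4-diol
Product: 18 2-[(1S)-1-(tert-butyldimethylsilyloxy)-4-methylpent-3-enyl]-5,8-bis(trimethylsilyloxy)-1,4-naphthoquinone
Conditions: Ag2O (2 equiv), MgSO4, CH2Cl2, 0 °C to 25 °C; filtration through Celite, used crude
Reagents that add atoms: none
Why: Ag2O is a neutral, heterogeneous two-electron oxidant (hydroquinone-to-quinone oxidation), so it should convert the C1/C4 diol into the quinone without touching the silyl ethers or the alkene, and it ends the electron-rich stage at which the benzylic C–O bond could ionise.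

Step 9
Reactants: 18 2-[(1S)-1-(tert-butyldimethylsilyloxy)-4-methylpent-3-enyl]-5,8-bis(trimethylsilyloxy)-1,4-naphthoquinone
Product: 20 alkannin, 5,8-dihydroxy-2-[(1S)-1-hydroxy-4-methylpent-3-enyl]-1,4-naphthoquinone, via O-TBS-alkannin 19 (not isolated)
Conditions: HF·pyridine (excess), pyridine, THF, 0 °C to 25 °C
Reagents that add atoms: none
Why: Fluoride-driven desilylation first frees the two peri phenols and then the secondary carbinol, only O–Si bonds being broken so that the (S)-centre is retained, and the weakly acidic, pyridine-buffered medium avoids the basic conditions under which the quinone could tautomerise through the hydrogen on the carbinol carbon.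

Step 10
Reactants: 20 alkannin; 21 isovaleric acid (3-methylbutanoic acid)
Product: 23 isovalerylalkannin, (1S)-1-(5,8-dihydroxy-1,4-dioxo-1,4-dihydronaphthalen-2-yl)-4-methylpent-3-enyl 3-methylbutanoate, via O-isovaleryl-N,N'-dicyclohexylisourea 22 (not isolated)
Conditions: N,N'-dicyclohexylcarbodiimide (DCC, 1.2 equiv), 4-(dimethylamino)pyridine (DMAP, 0.1 equiv), CH2Cl2, 0 °C to 25 °C
Reagents that add atoms: none
Why: Steglich esterification, in which the carbodiimide-activated acid is passed by DMAP to the only free nucleophilic hydroxyl, since the C5 and C8 phenols are tied up in hydrogen bonds to the quinone carbonyls, and acylation at oxygen leaves the (S)-configuration unchanged.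

Compound list
1 | 4-methylpent-3-enoic acid | CC(C)=CCC(=O)O | starting material
2 | 1-(4-methylpent-3-enoyl)-1H-imidazole | CC(C)=CCC(=O)n1ccnc1 | intermediate
3 | N-methoxy-N,4-dimethylpent-3-enamide | CC(C)=CCC(=O)N(C)OC | intermediate
4 | 1-bromo-2,5-dimethoxybenzene | COc1ccc(OC)c(Br)c1 | starting material
5 | (2,5-dimethoxyphenyl)lithium | [Li]c1cc(OC)ccc1OC | intermediate
6 | lithium 1-(2,5-dimethoxyphenyl)-1-[methoxy(methyl)amino]-4-methylpent-3-en-1-olate (transient carbon unassigned) | COc1ccc(OC)c(c1)C(O[Li])(CC=C(C)C)N(C)OC | intermediate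
7 | 1-(2,5-dimethoxyphenyl)-4-methylpent-3-en-1-one | COc1ccc(OC)c(c1)C(=O)CC=C(C)C | intermediate
8 | 2-{[(1S)-1-(2,5-dimethoxyphenyl)-4-methylpent-3-en-1-yl]oxy}-1,3,2-benzodioxaborole | CC(C)=CC[C@H](OB1Oc2ccccc2O1)c1cc(OC)ccc1OC | intermediate
9 | (1S)-1-(2,5-dimethoxyphenyl)-4-methylpent-3-en-1-ol | CC(C)=CC[C@H](O)c1cc(OC)ccc1OC | intermediate
10 | tert-butyl{[(1S)-1-(2,5-dimethoxyphenyl)-4-methylpent-3-en-1-yl]oxy}dimethylsilane | CC(C)=CC[C@H](O[Si](C)(C)C(C)(C)C)c1cc(OC)ccc1OC | intermediate
11 | 2-[(1S)-1-(tert-butyldimethylsilyloxy)-4-methylpent-3-enyl]-1,4-benzoquinone | CC(C)=CC[C@H](O[Si](C)(C)C(C)(C)C)C1=CC(=O)C=CC1=O | intermediate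
12 | cyclohexane-1,4-dione | O=C1CCC(=O)CC1 | starting material
13 | 4-(trimethylsilyloxy)cyclohex-3-en-1-one | C[Si](C)(C)OC1=CCC(=O)CC1 | intermediate
14 | 1,4-bis(trimethylsilyloxy)cyclohexa-1,3-diene | C[Si](C)(C)OC1=CC=C(O[Si](C)(C)C)CC1 | intermediate
15 | 2-[(1S)-1-(tert-butyldimethylsilyloxy)-4-methylpent-3-enyl]-5,8-bis(trimethylsilyloxy)-4a,5,8,8a-tetrahydro-5,8-ethanonaphthalene-1,4-dione (cis-fused; transient ring centres unassigned) | CC(C)=CC[C@H](O[Si](C)(C)C(C)(C)C)C1=CC(=O)C2C(C1=O)C3(O[Si](C)(C)C)CCC2(O[Si](C)(C)C)C=C3 | intermediate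
16 | 2-[(1S)-1-(tert-butyldimethylsilyloxy)-4-methylpent-3-enyl]-5,8-bis(trimethylsilyloxy)-5,8-dihydro-5,8-ethanonaphthalene-1,4-diol | CC(C)=CC[C@H](O[Si](C)(C)C(C)(C)C)c1cc(O)c2c(c1O)C1(O[Si](C)(C)C)CCC2(O[Si](C)(C)C)C=C1 | intermediate
17 | 2-[(1S)-1-(tert-butyldimethylsilyloxy)-4-methylpent-3-enyl]-5,8-bis(trimethylsilyloxy)naphthalene-1,4-diol | CC(C)=CC[C@H](O[Si](C)(C)C(C)(C)C)c1cc(O)c2c(O[Si](C)(C)C)ccc(O[Si](C)(C)C)c2c1O | intermediate
18 | 2-[(1S)-1-(tert-butyldimethylsilyloxy)-4-methylpent-3-enyl]-5,8-bis(trimethylsilyloxy)-1,4-naphthoquinone | CC(C)=CC[C@H](O[Si](C)(C)C(C)(C)C)C1=CC(=O)c2c(O[Si](C)(C)C)ccc(O[Si](C)(C)C)c2C1=O | intermediate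
19 | O-TBS-alkannin, 2-[(1S)-1-(tert-butyldimethylsilyloxy)-4-methylpent-3-enyl]-5,8-dihydroxy-1,4-naphthoquinone | CC(C)=CC[C@H](O[Si](C)(C)C(C)(C)C)C1=CC(=O)c2c(O)ccc(O)c2C1=O | intermediate
20 | alkannin, 5,8-dihydroxy-2-[(1S)-1-hydroxy-4-methylpent-3-enyl]-1,4-naphthoquinone | CC(C)=CC[C@H](O)C1=CC(=O)c2c(O)ccc(O)c2C1=O | intermediate
21 | isovaleric acid (3-methylbutanoic acid) | CC(C)CC(=O)O | starting material
22 | O-isovaleryl-N,N'-dicyclohexylisourea | CC(C)CC(=O)OC(=NC1CCCCC1)NC1CCCCC1 | intermediate
23 | isovalerylalkannin, (1S)-1-(5,8-dihydroxy-1,4-dioxo-1,4-dihydronaphthalen-2-yl)-4-methylpent-3-enyl 3-methylbutanoate | CC(C)=CC[C@H](OC(=O)CC(C)C)C1=CC(=O)c2c(O)ccc(O)c2C1=O | target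

Total step count: 10. Longest linear sequence: 9 steps (steps 1 to 5, then 7 to 10, from 4-methylpent-3-enoic acid); step 6 is a one-step branch.

Steps most likely to fail

Step 7. Three processes could defeat it. The electron-rich diene may reduce the quinone by hydride transfer in place of adding to it. Ethylene loss at the hydroquinone oxidation level may need temperatures at which the ortho-hydroxybenzylic silyl ether begins to eliminate towards a quinone methide, which would erode the (S)-centre. The aryl trimethylsilyl ethers may also be lost on prolonged heating. The fallback sets out from quinone 11 and builds ring A with a different four-carbon partner that needs neither extrusion nor heat nor a later oxidation. 2,5-Bis(trimethylsilyloxy)furan F1 would be made from succinic anhydride with TMSCl, Et3N and catalytic ZnCl2 in MeCN and added to 11 in CH2Cl2 at 25 °C. The resulting oxygen-bridged cycloadduct F2 should open on dilute acid work-up with loss of both trimethylsilyl groups and tautomerise directly to the naphthazarin oxidation level. This is the known use of such furans as bisketene equivalents towards quinones. The fallback comes back to the route at O-TBS-alkannin 19, which is then taken to 20 under the conditions of step 9.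

Step 9. Cleavage of the hindered secondary TBS ether may be slow. Long exposure to acidic fluoride could then let the freed hydroxyl close onto the prenyl alkene, or let the benzylic C–O bond ionise in the benzenoid tautomer with partial racemisation. The fallback sets out from alcohol 9, keeps the key step, and carries the carbinol as a trimethylsilyl ether so that all three silyl groups fall together under very mild acid. Alcohol 9 would be oxidised without protection by (NH4)2Ce(NO3)6 in MeCN/H2O at 0 °C to 2-[(1S)-1-hydroxy-4-methylpent-3-enyl]-1,4-benzoquinone F3. This is silylated under neutral conditions with N,O-bis(trimethylsilyl)acetamide in CH2Cl2 to 2-[(1S)-4-methyl-1-(trimethylsilyloxy)pent-3-enyl]-1,4-benzoquinone F4. Cycloaddition with 14 as in step 7 would pass through the bicyclic enedione adduct F5 and the bridged hydroquinone F6 to the tris(trimethylsilyl) naphthalene-1,4-diol F7. Ag2O as in step 8 would give the tris(trimethylsilyl) naphthoquinone F8, and citric acid in MeOH at 0 °C should then release alkannin 20, where the route is rejoined.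

Step 3. Facial discrimination may be poor, because the ortho-methoxy group can compete for the boron centre and the uncatalysed background reduction is unselective, so the enantiomeric purity could be eroded. The fallback sets out from ketone 7 and returns at alcohol 9 by a different mode of hydride delivery. It is an asymmetric transfer hydrogenation with RuCl[(S,S)-TsDPEN](p-cymene), whose ligand is (S,S)-N-(p-toluenesulfonyl)-1,2-diphenylethylenediamine, in HCO2H/Et3N (5:2) at 25 °C. The outer-sphere ruthenium hydride recognises the aryl group by a CH–π contact, not by size, and the (S,S)-catalyst should give the (S)-alcohol from aryl alkyl ketones. No borane is present, so the alkene is not at risk, and no new compound is made (F0).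

Further compounds
F1 | step 7 | 2,5-bis(trimethylsilyloxy)furan | C[Si](C)(C)Oc1ccc(O[Si](C)(C)C)o1
F2 | step 7 | 2-[(1S)-1-(tert-butyldimethylsilyloxy)-4-methylpent-3-enyl]-5,8-bis(trimethylsilyloxy)-4a,5,8,8a-tetrahydro-5,8-epoxynaphthalene-1,4-dione | CC(C)=CC[C@H](O[Si](C)(C)C(C)(C)C)C1=CC(=O)C2C(C1=O)C3(O[Si](C)(C)C)C=CC2(O[Si](C)(C)C)O3
F3 | step 9 | 2-[(1S)-1-hydroxy-4-methylpent-3-enyl]-1,4-benzoquinone | CC(C)=CC[C@H](O)C1=CC(=O)C=CC1=O
F4 | step 9 | 2-[(1S)-4-methyl-1-(trimethylsilyloxy)pent-3-enyl]-1,4-benzoquinone | CC(C)=CC[C@H](O[Si](C)(C)C)C1=CC(=O)C=CC1=O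
F5 | step 9 | 2-[(1S)-4-methyl-1-(trimethylsilyloxy)pent-3-enyl]-5,8-bis(trimethylsilyloxy)-4a,5,8,8a-tetrahydro-5,8-ethanonaphthalene-1,4-dione | CC(C)=CC[C@H](O[Si](C)(C)C)C1=CC(=O)C2C(C1=O)C3(O[Si](C)(C)C)CCC2(O[Si](C)(C)C)C=C3
F6 | step 9 | 2-[(1S)-4-methyl-1-(trimethylsilyloxy)pent-3-enyl]-5,8-bis(trimethylsilyloxy)-5,8-dihydro-5,8-ethanonaphthalene-1,4-diol | CC(C)=CC[C@H](O[Si](C)(C)C)c1cc(O)c2c(c1O)C1(O[Si](C)(C)C)CCC2(O[Si](C)(C)C)C=C1
F7 | step 9 | 2-[(1S)-4-methyl-1-(trimethylsilyloxy)pent-3-enyl]-5,8-bis(trimethylsilyloxy)naphthalene-1,4-diol | CC(C)=CC[C@H](O[Si](C)(C)C)c1cc(O)c2c(O[Si](C)(C)C)ccc(O[Si](C)(C)C)c2c1O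
F8 | step 9 | 2-[(1S)-4-methyl-1-(trimethylsilyloxy)pent-3-enyl]-5,8-bis(trimethylsilyloxy)-1,4-naphthoquinone | CC(C)=CC[C@H](O[Si](C)(C)C)C1=CC(=O)c2c(O[Si](C)(C)C)ccc(O[Si](C)(C)C)c2C1=O
F0 | step 3 | none | none
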